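The carbocycle (C3a, C4, C5, C6, C7, C7a of the benzofuranone core) is disconnected at C5: a cyclopentanone triethylsilyl enol ether carrying the C7a silyloxy stereocentre and the C6 oxymethyl group takes up dibromocarbene, and the siloxy-dibromocyclopropane opens to a 2-bromocyclohex-2-enone. One operation inserts C5 between C4 and C6, makes the six-membered ring and leaves bromine on C5. The step exploits the C4(O)–C5=C6 array, an oxygenated carbon beside the tetrasubstituted ring alkene. The bromide is then exchanged for the (S)-sec-alkyl chain by Zweifel coupling with retention; the C4 ketone serves for alkylation at C3a, is kept during lactonisation and is reduced last.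

Key step: step 6

Remark: locants O1–C7a are those of the 1-benzofuran-2(3H)-one core of the target; compounds 1, 3, 7 (the S enantiomer) and (+)-sparteine are assumed to be purchasable.

Step 1
Reactants: 1 tert-butyldimethyl(prop-2-en-1-yloxy)silane
Product: 2 tert-butyldimethyl[3-(4,4,5,5-tetramethyl-1,3,2-dioxaborolan-2-yl)propoxy]silane
Conditions: HBpin, [Ir(cod)Cl]2 (1.5 mol %), Ph2PCH2PPh2 (3 mol %), CH2Cl2, 25 °C
Reagents that add atoms: pinacolborane, [H]B1OC(C)(C)C(C)(C)O1
Why: Iridium-catalysed hydroboration of the terminal alkene with pinacolborane should place boron on the terminal carbon (anti-Markovnikov hydroboration); no stereocentre is formed.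

Step 2
Reactants: 3 ethyl 2,4,6-tri(propan-2-yl)benzoate; 2 tert-butyldimethyl[3-(4,4,5,5-tetramethyl-1,3,2-dioxaborolan-2-yl)propoxy]silane
Product: 6 tert-butyldimethyl{[(4S)-4-(4,4,5,5-tetramethyl-1,3,2-dioxaborolan-2-yl)pentyl]oxy}silane, via lithiated benzoate 4 (not isolated), via boronate complex 5 (not isolated)
Conditions: s-BuLi, (+)-sparteine, Et2O, −78 °C, 5 h; then 2, −78 °C; then reflux, 16 h
Reagents that add atoms: none
Why: Sparteine-directed enantioselective deprotonation gives the (R)-lithiated benzoate 4, which is borylated by 2 with retention to 5 and then undergoes a stereospecific 1,2-metallate rearrangement with inversion (lithiation–borylation, a Matteson-type homologation), so that (+)-sparteine sets the S configuration of 6.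

Step 3
Reactants: 7 (4S)-4-[(tert-butyldimethylsilyl)oxy]cyclopent-2-en-1-one
Product: 8 (4S)-4-[(tert-butyldimethylsilyl)oxy]-2-(hydroxymethyl)cyclopent-2-en-1-one
Conditions: 37% aq. HCHO, imidazole, THF/H2O (1:1), 25 °C
Reagents that add atoms: formaldehyde, C=O
Why: Morita–Baylis–Hillman reaction: imidazole adds reversibly to the enone, the enolate is hydroxymethylated at C2 by formaldehyde and the catalyst is expelled, leaving the C4 stereocentre untouched.

Step 4
Reactants: 8 (4S)-4-[(tert-butyldimethylsilyl)oxy]-2-(hydroxymethyl)cyclopent-2-en-1-one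
Product: 9 (4S)-4-[(tert-butyldimethylsilyl)oxy]-2-{[(tert-butyldiphenylsilyl)oxy]methyl}cyclopent-2-en-1-one
Conditions: t-BuPh2SiCl, imidazole, CH2Cl2, 0 to 25 °C
Reagents that add atoms: tert-butyl(chloro)diphenylsilane, CC(C)(C)[Si](Cl)(c1ccccc1)c1ccccc1
Why: Imidazole-promoted silylation of the primary allylic alcohol gives an ether that is stable to base, organolithium reagents and mild acid.

Step 5
Reactants: 9 (4S)-4-[(tert-butyldimethylsilyl)oxy]-2-{[(tert-butyldiphenylsilyl)oxy]methyl}cyclopent-2-en-1-one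
Product: 10 {[(4R)-4-[(tert-butyldimethylsilyl)oxy]-2-{[(tert-butyldiphenylsilyl)oxy]methyl}cyclopent-1-en-1-yl]oxy}triethylsilane
Conditions: Et3SiH, RhCl(PPh3)3 (1 mol %), toluene, 50 °C
Reagents that add atoms: triethylsilane, CC[SiH](CC)CC
Why: Rhodium-catalysed 1,4-hydrosilylation of the enone (conjugate reduction) places hydrogen on C3 and silicon on oxygen, so the tetrasubstituted enol ether is formed regiospecifically and no metal enolate that could expel the neighbouring silyloxy groups is generated.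

Step 6
Reactants: 10 {[(4R)-4-[(tert-butyldimethylsilyl)oxy]-2-{[(tert-butyldiphenylsilyl)oxy]methyl}cyclopent-1-en-1-yl]oxy}triethylsilane
Product: 12 (5R)-2-bromo-5-[(tert-butyldimethylsilyl)oxy]-3-{[(tert-butyldiphenylsilyl)oxy]methyl}cyclohex-2-en-1-one, via dibromocyclopropane 11 (not isolated)
Conditions: CHBr3 (slight excess over base), KOt-Bu, hexane, −30 to 0 °C; then toluene, 80 °C
Reagents that add atoms: bromoform, BrC(Br)Br
Why: KOt-Bu and bromoform give singlet dibromocarbene by α-elimination, which adds in a concerted [2+1] cheletropic cycloaddition to the electron-rich enol ether C=C of 10 and so closes the cyclopropane of 11 (attack on either face is acceptable). On warming, 11 undergoes the thermally allowed disrotatory two-electron electrocyclic opening of the cyclopropane with loss of the endo bromide, pushed by the siloxy oxygen; the bond shared by the three- and five-membered rings breaks, so the carbene carbon becomes C5 between C4 and C6 and the five-membered ring becomes the six-membered one (a ring expansion, not a ring closure). Bromide then takes the triethylsilyl group from the oxocarbenium ion and leaves the 2-bromoenone. The closest known reaction type is the dihalocarbene ring expansion of cyclic silyl enol ethers to 2-halocycloalk-2-enones. No stereocentre is formed, both cyclopropane diastereomers converge on one product, and the silyloxy-bearing centre is not involved. The step needs chemoselective carbene addition and cleavage of the internal rather than an external cyclopropane bond: the first is secured because the enol ether is the only alkene, the second by the cis ring fusion (only the endo bromide can leave with inward rotation of the ring bonds) and by oxygen stabilisation of the cation.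

Step 7
Reactants: 12 (5R)-2-bromo-5-[(tert-butyldimethylsilyl)oxy]-3-{[(tert-butyldiphenylsilyl)oxy]methyl}cyclohex-2-en-1-one
Product: 13 {[(9R)-6-bromo-7-{[(tert-butyldiphenylsilyl)oxy]methyl}-1,4-dioxaspiro[4.5]dec-6-en-9-yl]oxy}(tert-butyl)dimethylsilane
Conditions: Me3SiOCH2CH2OSiMe3, Me3SiOTf (5 mol %), CH2Cl2, −78 to −20 °C
Reagents that add atoms: 1,2-bis(trimethylsilyloxy)ethane, C[Si](C)(C)OCCO[Si](C)(C)C
Why: Silyl-triflate-catalysed ketalisation masks the ketone as a dioxolane under conditions too mild to eliminate the β-silyloxy group, giving a 2-bromoenone ketal that tolerates organolithium reagents.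

Step 8
Reactants: 13 {[(9R)-6-bromo-7-{[(tert-butyldiphenylsilyl)oxy]methyl}-1,4-dioxaspiro[4.5]dec-6-en-9-yl]oxy}(tert-butyl)dimethylsilane; 6 tert-butyldimethyl{[(4S)-4-(4,4,5,5-tetramethyl-1,3,2-dioxaborolan-2-yl)pentyl]oxy}silane
Product: 16 tert-butyl{[(4S)-4-[(9R)-9-[(tert-butyldimethylsilyl)oxy]-7-{[(tert-butyldiphenylsilyl)oxy]methyl}-1,4-dioxaspiro[4.5]dec-6-en-6-yl]pentyl]oxy}dimethylsilane, via alkenyllithium 14 (not isolated), via alkenylboronate complex 15 (not isolated)
Conditions: t-BuLi (2.1 equiv), THF, −78 °C; then 6, −78 to 0 °C; I2, MeOH, −78 °C; NaOMe, MeOH, −78 to 25 °C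
Reagents that add atoms: none
Why: Zweifel olefination: bromine–lithium exchange gives alkenyllithium 14, which adds to boronic ester 6 to form boronate 15; iodination of the alkene triggers 1,2-migration of the sec-alkyl group from boron to C5 with retention at the migrating carbon, and methoxide-induced deboronative elimination of the β-iodoboronate restores the ring alkene, so the S centre of 6 is carried over unchanged.

Step 9
Reactants: 16 tert-butyl{[(4S)-4-[(9R)-9-[(tert-butyldimethylsilyl)oxy]-7-{[(tert-butyldiphenylsilyl)oxy]methyl}-1,4-dioxaspiro[4.5]dec-6-en-6-yl]pentyl]oxy}dimethylsilane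
Product: 17 (5R)-5-[(tert-butyldimethylsilyl)oxy]-2-[(2S)-5-[(tert-butyldimethylsilyl)oxy]pentan-2-yl]-3-{[(tert-butyldiphenylsilyl)oxy]methyl}cyclohex-2-en-1-one
Conditions: pyridinium p-toluenesulfonate (cat.), acetone/H2O (20:1), 25 °C
Reagents that add atoms: water, O
Why: Mild acid-catalysed hydrolysis of the allylic dioxolane returns the enone while the silyl ethers survive.

Step 10
Reactants: 17 (5R)-5-[(tert-butyldimethylsilyl)oxy]-2-[(2S)-5-[(tert-butyldimethylsilyl)oxy]pentan-2-yl]-3-{[(tert-butyldiphenylsilyl)oxy]methyl}cyclohex-2-en-1-one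
Product: 18 methyl 2-[(1S,6R)-6-[(tert-butyldimethylsilyl)oxy]-3-[(2S)-5-[(tert-butyldimethylsilyl)oxy]pentan-2-yl]-4-{[(tert-butyldiphenylsilyl)oxy]methyl}-2-oxocyclohex-3-en-1-yl]acetate
Conditions: LiN(i-Pr)2 (1.1 equiv), THF, −78 °C; then BrCH2CO2Me, DMPU, −78 to −40 °C
Reagents that add atoms: methyl bromoacetate, COC(=O)CBr
Why: Kinetic deprotonation gives the cross-conjugated α′-enolate (the only α-carbon that carries hydrogen), which is alkylated by methyl bromoacetate anti to the adjacent silyloxy group (enolate alkylation), setting the new centre trans to the C7a oxygen.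

Step 11
Reactants: 18 methyl 2-[(1S,6R)-6-[(tert-butyldimethylsilyl)oxy]-3-[(2S)-5-[(tert-butyldimethylsilyl)oxy]pentan-2-yl]-4-{[(tert-butyldiphenylsilyl)oxy]methyl}-2-oxocyclohex-3-en-1-yl]acetate
Product: 20 (3aS,7aR)-6-{[(tert-butyldiphenylsilyl)oxy]methyl}-5-[(2S)-5-hydroxypentan-2-yl]-3,3a,7,7a-tetrahydro-1-benzofuran-2,4-dione, via dihydroxy keto ester 19 (not isolated)
Conditions: camphor-10-sulfonic acid (0.2 equiv), MeOH/CH2Cl2, 0 to 25 °C; then toluene, 50 °C
Reagents that add atoms: none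
Why: Acid-catalysed methanolysis removes the two tert-butyldimethylsilyl ethers but not the more robust tert-butyldiphenylsilyl ether, and the freed ring hydroxyl closes the trans-fused γ-lactone by intramolecular transesterification (lactonisation) while C4 is still a ketone and cannot compete.

Step 12
Reactants: 20 (3aS,7aR)-6-{[(tert-butyldiphenylsilyl)oxy]methyl}-5-[(2S)-5-hydroxypentan-2-yl]-3,3a,7,7a-tetrahydro-1-benzofuran-2,4-dione
Product: 21 (3aR,4S,7aR)-6-{[(tert-butyldiphenylsilyl)oxy]methyl}-4-hydroxy-5-[(2S)-5-hydroxypentan-2-yl]-3a,4,7,7a-tetrahydro-1-benzofuran-2(3H)-one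
Conditions: LiBH(s-Bu)3 (2.5 equiv), THF, −78 °C; then H2O
Reagents that add atoms: none
Why: The bulky hydride should attack the ketone along the equatorial trajectory, away from the axial C7a hydrogen, to give the axial 4-alcohol cis to the C3a–C3 bond (substrate-controlled 1,2-reduction; the fully substituted β-carbon blocks conjugate reduction).

Step 13
Reactants: 21 (3aR,4S,7aR)-6-{[(tert-butyldiphenylsilyl)oxy]methyl}-4-hydroxy-5-[(2S)-5-hydroxypentan-2-yl]-3a,4,7,7a-tetrahydro-1-benzofuran-2(3H)-one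
Product: 24 (3aR,4S,7aR)-6-{[(tert-butyldiphenylsilyl)oxy]methyl}-4-hydroxy-5-[(2S)-5-hydroxypentan-2-yl]-3-methylidene-3a,4,7,7a-tetrahydro-1-benzofuran-2(3H)-one, via Mannich base 22 (not isolated), via ammonium iodide 23 (not isolated)
Conditions: LiN(i-Pr)2 (3.5 equiv), THF, −78 °C; [H2C=NMe2]I, −78 to 0 °C; MeI, MeOH, 25 °C; NaHCO3, EtOAc/H2O, 25 °C
Reagents that add atoms: dimethylmethylideneammonium iodide, C=[N+](C)C.[I-]; iodomethane, CI (its methyl group stays only in intermediate 23)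
Why: Excess amide base forms the lactone enolate beside the two alkoxides (the enolate also shields the lactone carbonyl from the C4 alkoxide), a Mannich reaction with the iminium salt gives amine 22, and quaternisation followed by mild base-induced elimination of trimethylamine installs the exocyclic methylidene (α-methylenation of a lactone).

Step 14
Reactants: 24 (3aR,4S,7aR)-6-{[(tert-butyldiphenylsilyl)oxy]methyl}-4-hydroxy-5-[(2S)-5-hydroxypentan-2-yl]-3-methylidene-3a,4,7,7a-tetrahydro-1-benzofuran-2(3H)-one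
Product: 25 (4S)-4-[(3aR,4S,7aR)-6-{[(tert-butyldiphenylsilyl)oxy]methyl}-4-hydroxy-3-methylidene-2-oxo-2,3,3a,4,7,7a-hexahydro-1-benzofuran-5-yl]pentyl acetate
Conditions: Ac2O (1.1 equiv), 2,4,6-collidine, CH2Cl2, −20 to 0 °C
Reagents that add atoms: acetic anhydride, CC(=O)OC(C)=O
Why: Acylation with a slight excess of anhydride at low temperature should take the unhindered primary hydroxyl in preference to the axial secondary allylic hydroxyl flanked by the tetrasubstituted alkene (chemoselective esterification).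

Step 15
Reactants: 25 (4S)-4-[(3aR,4S,7aR)-6-{[(tert-butyldiphenylsilyl)oxy]methyl}-4-hydroxy-3-methylidene-2-oxo-2,3,3a,4,7,7a-hexahydro-1-benzofuran-5-yl]pentyl acetate
Product: 26 (4S)-4-[(3aR,4S,7aR)-4-hydroxy-6-(hydroxymethyl)-3-methylidene-2-oxo-2,3,3a,4,7,7a-hexahydro-1-benzofuran-5-yl]pentyl acetate
Conditions: HF·pyridine, pyridine/THF, 0 to 25 °C
Reagents that add atoms: none
Why: Fluoride-mediated desilylation under buffered acidic conditions cleaves the silyl ether without harming the acetate or the α-methylene lactone.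

Step 16
Reactants: 26 (4S)-4-[(3aR,4S,7aR)-4-hydroxy-6-(hydroxymethyl)-3-methylidene-2-oxo-2,3,3a,4,7,7a-hexahydro-1-benzofuran-5-yl]pentyl acetate
Product: 27 [(3aR,4S,7aR)-5-[(2S)-5-(acetyloxy)pentan-2-yl]-4-hydroxy-3-methylidene-2-oxo-2,3,3a,4,7,7a-hexahydro-1-benzofuran-6-yl]methyl 2-methylprop-2-enoate
Conditions: methacrylic anhydride (1.2 equiv), Et3N, 4-(dimethylamino)pyridine (5 mol %), CH2Cl2, −20 to 0 °C
Reagents that add atoms: methacrylic anhydride, C=C(C)C(=O)OC(=O)C(C)=C
Why: Amine-catalysed acylation at low temperature should esterify the primary allylic hydroxyl in preference to the hindered secondary one (chemoselective esterification), giving the target.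

Compound list
1 | tert-butyldimethyl(prop-2-en-1-yloxy)silane | C=CCO[Si](C)(C)C(C)(C)C | starting material
2 | tert-butyldimethyl[3-(4,4,5,5-tetramethyl-1,3,2-dioxaborolan-2-yl)propoxy]silane | CC(C)(C)[Si](C)(C)OCCCB1OC(C)(C)C(C)(C)O1 | intermediate
3 | ethyl 2,4,6-tri(propan-2-yl)benzoate | CCOC(=O)c1c(C(C)C)cc(C(C)C)cc1C(C)C | starting material
4 | (1R)-1-lithioethyl 2,4,6-tri(propan-2-yl)benzoate, (+)-sparteine complex | C[C@@H]([Li])OC(=O)c1c(C(C)C)cc(C(C)C)cc1C(C)C | intermediate
5 | lithium boronate complex from 4 and 2 (R at the oxygen-bearing carbon) | [Li+].C[C@H](OC(=O)c1c(C(C)C)cc(C(C)C)cc1C(C)C)[B-]2(CCCO[Si](C)(C)C(C)(C)C)OC(C)(C)C(C)(C)O2 | intermediate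
6 | tert-butyldimethyl{[(4S)-4-(4,4,5,5-tetramethyl-1,3,2-dioxaborolan-2-yl)pentyl]oxy}silane | C[C@@H](CCCO[Si](C)(C)C(C)(C)C)B1OC(C)(C)C(C)(C)O1 | intermediate
7 | (4S)-4-[(tert-butyldimethylsilyl)oxy]cyclopent-2-en-1-one | O=C1C=C[C@@H](O[Si](C)(C)C(C)(C)C)C1 | starting material
8 | (4S)-4-[(tert-butyldimethylsilyl)oxy]-2-(hydroxymethyl)cyclopent-2-en-1-one | O=C1C(CO)=C[C@@H](O[Si](C)(C)C(C)(C)C)C1 | intermediate
9 | (4S)-4-[(tert-butyldimethylsilyl)oxy]-2-{[(tert-butyldiphenylsilyl)oxy]methyl}cyclopent-2-en-1-one | O=C1C(CO[Si](c2ccccc2)(c2ccccc2)C(C)(C)C)=C[C@@H](O[Si](C)(C)C(C)(C)C)C1 | intermediate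
10 | {[(4R)-4-[(tert-butyldimethylsilyl)oxy]-2-{[(tert-butyldiphenylsilyl)oxy]methyl}cyclopent-1-en-1-yl]oxy}triethylsilane | CC[Si](CC)(CC)OC1=C(CO[Si](c2ccccc2)(c2ccccc2)C(C)(C)C)C[C@@H](O[Si](C)(C)C(C)(C)C)C1 | intermediate
11 | 6,6-dibromo-3-[(tert-butyldimethylsilyl)oxy]-5-{[(tert-butyldiphenylsilyl)oxy]methyl}-1-[(triethylsilyl)oxy]bicyclo[3.1.0]hexane (both cyclopropane-face diastereomers; silyloxy-bearing C3 as in 10) | CC[Si](CC)(CC)OC12C[C@H](O[Si](C)(C)C(C)(C)C)CC1(CO[Si](c3ccccc3)(c3ccccc3)C(C)(C)C)C2(Br)Br | intermediate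
12 | (5R)-2-bromo-5-[(tert-butyldimethylsilyl)oxy]-3-{[(tert-butyldiphenylsilyl)oxy]methyl}cyclohex-2-en-1-one | O=C1C(Br)=C(CO[Si](c2ccccc2)(c2ccccc2)C(C)(C)C)C[C@@H](O[Si](C)(C)C(C)(C)C)C1 | intermediate
13 | {[(9R)-6-bromo-7-{[(tert-butyldiphenylsilyl)oxy]methyl}-1,4-dioxaspiro[4.5]dec-6-en-9-yl]oxy}(tert-butyl)dimethylsilane | BrC1=C(CO[Si](c2ccccc2)(c2ccccc2)C(C)(C)C)C[C@@H](O[Si](C)(C)C(C)(C)C)CC13OCCO3 | intermediate
14 | [(9R)-9-[(tert-butyldimethylsilyl)oxy]-7-{[(tert-butyldiphenylsilyl)oxy]methyl}-1,4-dioxaspiro[4.5]dec-6-en-6-yl]lithium | [Li]C1=C(CO[Si](c2ccccc2)(c2ccccc2)C(C)(C)C)C[C@@H](O[Si](C)(C)C(C)(C)C)CC13OCCO3 | intermediate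
15 | lithium boronate complex from 14 and 6 (alkenyl and (S)-sec-alkyl groups on the pinacolato boron) | [Li+].C[C@@H](CCCO[Si](C)(C)C(C)(C)C)[B-]1(OC(C)(C)C(C)(C)O1)C1=C(CO[Si](c2ccccc2)(c2ccccc2)C(C)(C)C)C[C@@H](O[Si](C)(C)C(C)(C)C)CC13OCCO3 | intermediate
16 | tert-butyl{[(4S)-4-[(9R)-9-[(tert-butyldimethylsilyl)oxy]-7-{[(tert-butyldiphenylsilyl)oxy]methyl}-1,4-dioxaspiro[4.5]dec-6-en-6-yl]pentyl]oxy}dimethylsilane | CC(C)(C)[Si](C)(C)OCCC[C@H](C)C1=C(CO[Si](c2ccccc2)(c2ccccc2)C(C)(C)C)C[C@@H](O[Si](C)(C)C(C)(C)C)CC13OCCO3 | intermediate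
17 | (5R)-5-[(tert-butyldimethylsilyl)oxy]-2-[(2S)-5-[(tert-butyldimethylsilyl)oxy]pentan-2-yl]-3-{[(tert-butyldiphenylsilyl)oxy]methyl}cyclohex-2-en-1-one | O=C1C([C@@H](C)CCCO[Si](C)(C)C(C)(C)C)=C(CO[Si](c2ccccc2)(c2ccccc2)C(C)(C)C)C[C@@H](O[Si](C)(C)C(C)(C)C)C1 | intermediate
18 | methyl 2-[(1S,6R)-6-[(tert-butyldimethylsilyl)oxy]-3-[(2S)-5-[(tert-butyldimethylsilyl)oxy]pentan-2-yl]-4-{[(tert-butyldiphenylsilyl)oxy]methyl}-2-oxocyclohex-3-en-1-yl]acetate | O=C1C([C@@H](C)CCCO[Si](C)(C)C(C)(C)C)=C(CO[Si](c2ccccc2)(c2ccccc2)C(C)(C)C)C[C@@H](O[Si](C)(C)C(C)(C)C)[C@@H]1CC(=O)OC | intermediate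
19 | methyl 2-[(1S,6R)-4-{[(tert-butyldiphenylsilyl)oxy]methyl}-6-hydroxy-3-[(2S)-5-hydroxypentan-2-yl]-2-oxocyclohex-3-en-1-yl]acetate | O=C1C([C@@H](C)CCCO)=C(CO[Si](c2ccccc2)(c2ccccc2)C(C)(C)C)C[C@@H](O)[C@@H]1CC(=O)OC | intermediate
20 | (3aS,7aR)-6-{[(tert-butyldiphenylsilyl)oxy]methyl}-5-[(2S)-5-hydroxypentan-2-yl]-3,3a,7,7a-tetrahydro-1-benzofuran-2,4-dione | CC(C)(C)[Si](c1ccccc1)(c1ccccc1)OCC1=C([C@@H](C)CCCO)C(=O)[C@H]2CC(=O)O[C@@H]2C1 | intermediate
21 | (3aR,4S,7aR)-6-{[(tert-butyldiphenylsilyl)oxy]methyl}-4-hydroxy-5-[(2S)-5-hydroxypentan-2-yl]-3a,4,7,7a-tetrahydro-1-benzofuran-2(3H)-one | CC(C)(C)[Si](c1ccccc1)(c1ccccc1)OCC1=C([C@@H](C)CCCO)[C@@H](O)[C@H]2CC(=O)O[C@@H]2C1 | intermediate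
22 | 3-[(dimethylamino)methyl] derivative of 21 (C3 epimers) | CC(C)(C)[Si](c1ccccc1)(c1ccccc1)OCC1=C([C@@H](C)CCCO)[C@@H](O)[C@H]2C(CN(C)C)C(=O)O[C@@H]2C1 | intermediate
23 | N-methyl ammonium iodide of 22 | [I-].CC(C)(C)[Si](c1ccccc1)(c1ccccc1)OCC1=C([C@@H](C)CCCO)[C@@H](O)[C@H]2C(C[N+](C)(C)C)C(=O)O[C@@H]2C1 | intermediate
24 | (3aR,4S,7aR)-6-{[(tert-butyldiphenylsilyl)oxy]methyl}-4-hydroxy-5-[(2S)-5-hydroxypentan-2-yl]-3-methylidene-3a,4,7,7a-tetrahydro-1-benzofuran-2(3H)-one | CC(C)(C)[Si](c1ccccc1)(c1ccccc1)OCC1=C([C@@H](C)CCCO)[C@@H](O)[C@H]2C(=C)C(=O)O[C@@H]2C1 | intermediate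
25 | (4S)-4-[(3aR,4S,7aR)-6-{[(tert-butyldiphenylsilyl)oxy]methyl}-4-hydroxy-3-methylidene-2-oxo-2,3,3a,4,7,7a-hexahydro-1-benzofuran-5-yl]pentyl acetate | CC(C)(C)[Si](c1ccccc1)(c1ccccc1)OCC1=C([C@@H](C)CCCOC(C)=O)[C@@H](O)[C@H]2C(=C)C(=O)O[C@@H]2C1 | intermediate
26 | (4S)-4-[(3aR,4S,7aR)-4-hydroxy-6-(hydroxymethyl)-3-methylidene-2-oxo-2,3,3a,4,7,7a-hexahydro-1-benzofuran-5-yl]pentyl acetate | OCC1=C([C@@H](C)CCCOC(C)=O)[C@@H](O)[C@H]2C(=C)C(=O)O[C@@H]2C1 | intermediate
27 | [(3aR,4S,7aR)-5-[(2S)-5-(acetyloxy)pentan-2-yl]-4-hydroxy-3-methylidene-2-oxo-2,3,3a,4,7,7a-hexahydro-1-benzofuran-6-yl]methyl 2-methylprop-2-enoate | C=C(C)C(=O)OCC1=C([C@@H](C)CCCOC(C)=O)[C@@H](O)[C@H]2C(=C)C(=O)O[C@@H]2C1 | target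

Total step count: 16. Longest linear sequence: 14 steps (7 to 27, steps 3 to 16); boronic ester 6 is made in 2 steps and joins in step 8.

Steps most likely to fail

Step 8. The alkenyllithium is flanked by the spiro-ketal carbon and the silyloxymethyl-bearing carbon, so addition to the secondary boronic ester may be too slow; alternatively the β-iodoboronate may fail to eliminate within the ring. Either way protonated or iodinated alkene would result instead of coupling. The fallback sets out from 13 and comes back at 16 by a stereoretentive Negishi coupling. (R)-γ-Valerolactone is reduced with LiAlH4 to (4R)-pentane-1,4-diol F1. Silylation of the primary hydroxyl (t-BuMe2SiCl, imidazole) gives (2R)-5-[(tert-butyldimethylsilyl)oxy]pentan-2-ol F2. An Appel reaction (I2, PPh3, imidazole) converts it with inversion into tert-butyl{[(4S)-4-iodopentyl]oxy}dimethylsilane F3. Iodine–lithium exchange with retention (t-BuLi, pentane/Et2O, −100 °C, inverse addition) and transmetallation with Me3SiCH2ZnBr·LiBr give the configurationally stable {(2S)-5-[(tert-butyldimethylsilyl)oxy]pentan-2-yl}[(trimethylsilyl)methyl]zinc F4. This is coupled with bromide 13 under [Pd(μ-I)(Pt-Bu3)]2 catalysis at −25 °C with retention to give 16.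

Step 10. The α′-enolate carries a β-silyloxy group; loss of silyloxide (E1cB) followed by tautomerisation to a phenol may outrun alkylation. The fallback sets out from 17 and comes back at 18, and alkylates a neutral enol derivative under Lewis acid instead of the lithium enolate. 17 is converted with t-BuMe2SiOTf/Et3N (CH2Cl2, −78 to 0 °C) into the cross-conjugated silyl dienol ether of 17 F5. F5 is alkylated anti to the ring silyloxy group with methyl 2-chloro-2-(phenylsulfanyl)acetate and ZnBr2 to give methyl 2-(phenylsulfanyl)-2-[ring of 18]acetate F6. Bu3SnH/AIBN (toluene, 80 °C) then removes sulfur and gives 18.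

Step 12. Facial selectivity may be poor: if hydride enters along the axial trajectory, the equatorial C4 epimer forms. The fallback sets out from 20 and comes back at 21 by making that epimer on purpose and inverting it. Luche reduction (NaBH4, CeCl3·7H2O, MeOH, −78 °C) should give the (3aR,4R,7aR)-4-epimer of 21 F7. Mitsunobu reaction with chloroacetic acid (PPh3, diisopropyl azodicarboxylate, THF, 0 °C) inverts C4 and also esterifies the primary alcohol, giving the bis(chloroacetate) of 21 F8. Thiourea/NaHCO3 in EtOH (40 °C) removes both chloroacetates and gives 21.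

Further compounds
F1 | step 8 | (4R)-pentane-1,4-diol | C[C@@H](O)CCCO
F2 | step 8 | (2R)-5-[(tert-butyldimethylsilyl)oxy]pentan-2-ol | C[C@@H](O)CCCO[Si](C)(C)C(C)(C)C
F3 | step 8 | tert-butyl{[(4S)-4-iodopentyl]oxy}dimethylsilane | C[C@H](I)CCCO[Si](C)(C)C(C)(C)C
F4 | step 8 | {(2S)-5-[(tert-butyldimethylsilyl)oxy]pentan-2-yl}[(trimethylsilyl)methyl]zinc | C[C@H]([Zn]C[Si](C)(C)C)CCCO[Si](C)(C)C(C)(C)C
F5 | step 10 | cross-conjugated tert-butyldimethylsilyl dienol ether of 17 | CC(C)(C)[Si](C)(C)OC1=C[C@H](O[Si](C)(C)C(C)(C)C)CC(CO[Si](c2ccccc2)(c2ccccc2)C(C)(C)C)=C1[C@@H](C)CCCO[Si](C)(C)C(C)(C)C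
F6 | step 10 | methyl 2-(phenylsulfanyl)-2-[ring of 18]acetate (ring configuration as in 18, sulfur-bearing carbon as a mixture) | O=C1C([C@@H](C)CCCO[Si](C)(C)C(C)(C)C)=C(CO[Si](c2ccccc2)(c2ccccc2)C(C)(C)C)C[C@@H](O[Si](C)(C)C(C)(C)C)[C@@H]1C(Sc1ccccc1)C(=O)OC
F7 | step 12 | (3aR,4R,7aR)-4-epimer of 21 | CC(C)(C)[Si](c1ccccc1)(c1ccccc1)OCC1=C([C@@H](C)CCCO)[C@H](O)[C@H]2CC(=O)O[C@@H]2C1
F8 | step 12 | bis(chloroacetate) of 21 | CC(C)(C)[Si](c1ccccc1)(c1ccccc1)OCC1=C([C@@H](C)CCCOC(=O)CCl)[C@@H](OC(=O)CCl)[C@H]2CC(=O)O[C@@H]2C1
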